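## Analysis of the target

Compound 26 is a bicyclic labdane acid. It is a trans-fused decalin (ring A: C1–C5 and C10; ring B: C5–C10) with an exocyclic methylene at C8 (C17). C9 carries a chain (C11–C16) that ends in an E-configured 3-methylpent-2-enoic acid.

There are four stereocentres: C4 (R), C5 (R), C9 (S) and C10 (R). H5 is α and the C10 methyl group (C20) is β, so the ring fusion is trans. The C9 chain is β and equatorial. At the quaternary C4 the acetoxymethyl carbon (C18) is α and equatorial, and the methyl group (C19) is β and axial, syn to C20.

C4 and C10 are quaternary carbons in a 1,3-relationship with C5 between them. Ring A has no other functional group, so neither centre can lean on a carbonyl that stays in the target.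

The sensitive groups are:
- the exocyclic alkene, which moves into the ring under protic acid;
- the primary acetate, which would not survive an ester hydrolysis at C15;
- the trisubstituted C13=C14 bond, whose geometry a simple ketone olefination does not secure.

The hard part is C4: two one-carbon substituents of similar size must be told apart, and that choice must be relayed to C5 and from there to C10 and C9.

The route rests on the fact that C4 is β and C5 is α to C10. With C10 as a ring A ketone, C4 is made by conjugate methylation of an enone that already carries the CH2O group, and C5 by alkylation of the enolate so formed.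

## Retrosynthetic reasoning

**26 ⇒ 25.** The O–acetyl bond is cut last. With the C15 acid already free in 25, the final step is an acetylation, and no ester has to be hydrolysed beside the acetate.

**25 ⇒ 22.** C13–C16 and C14–C15 are cut together, back to the terminal alkyne of 22. Syn carbometallation with 6 puts the methyl group on C13 and the metal on C14 (alkenylalane 23). Carboxylation of C14 with retention then fixes the E geometry by mechanism. A carbonyl olefination at a C13 methyl ketone would leave the geometry to a modest thermodynamic preference. The forward reaction has to tolerate the free hydroxyl group and the C8=C17 alkene.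

**22 ⇒ 21 ⇒ 20.** Both silyl groups of 21 are removed in one operation, and C8=C17 is traced to the C8 ketone of 20 by methylenation. A ketone at C8 serves twice: it makes C9 epimerisable, so the equatorial β chain is reached by equilibration, and it is the handle by which ring B is closed.

**20 ⇒ 19 ⇒ 18.** Ring B is opened at C9–C10. In the forward sense a tertiary cation at C10, generated from the carbinol of 18, is attacked by the C8 enol through C9. This bond is chosen because C10 is the one ring B atom whose other substituents (C1, C5, C20) are already in ring A. The axial C19 methyl group set in the key step steers C9 to the α face of C10, which gives the trans fusion. A plain C8 ketone would enolise towards C7 as readily as towards C9 and would be captured at oxygen. The ester on C9 in 18 and 19 makes C9 the only nucleophilic carbon and holds the enol in a chelate. It is deleted on the way to 20, which also lets C9 settle.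

**18 ⇒ 13 + 16.** C8–C9 is cut as a crossed Claisen acylation: the enolate 17 of ester 16 opens lactone 13. The lactone stores C8 at the acid oxidation level, protects the C10 hydroxyl, and releases it when C8 becomes a ketone. The whole side chain, with C13≡C14 masked as a silylalkyne, arrives in one piece.

**16 ⇒ 14.** Ester 16 is the one-carbon homologue of the commercial chloride 14 through its Grignard reagent 15. The carbon added is the one later lost from C9.

**13 ⇒ 12 ⇒ 11 ⇒ 10.** These are functional-group changes. The lactone carbonyl C8 is the terminal carbon of the allyl group of 10 (hydroboration to 12, then oxidative lactonisation). The C10 carbinol of 11 arises by addition of a methyl nucleophile (C20) to the ring A ketone of 10. Adding C20 first keeps the ketone from interfering with the hydroboration.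

**10 ⇒ 5 + 6 + 7.** The key disconnection cuts C4–C19 and C5–C6. In enone 5 the β-carbon C4 already carries its ring bonds and the CH2O group, so methyl transfer from 6 creates the quaternary centre with both exocyclic ligands in final form. The resulting enolate 8 is fixed between C10 and C5, where allyl iodide 7 delivers C6–C8 of ring B. The forward reaction must achieve enantioface selection at C4 by the catalyst and allylation of C5 anti to the CH2O group. Cutting C4–C18 instead would need an asymmetric conjugate hydroxymethylation, which is far less developed.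

**5 ⇒ 4 ⇒ 2 + 3 ⇒ 1.** Silyl ether 5 comes from alcohol 4, whose C4–C18 bond is cut as a cross-coupling between enol triflate 2 (from dione 1) and stannane 3. This reaches 5 in three reliable steps and leaves the uncertainty of the route in the key step.

## Alternatives that were turned down

**Alternative 1:** Both rings are cut at once, at C5–C10 and C8–C9. Forward, the acyclic trienal A1 would undergo an intramolecular Diels–Alder reaction under a chiral Lewis acid to give the trans-fused adduct A2.
- For: C5, C8, C9 and C10 and the trans ring fusion come from one concerted step, and C10 becomes quaternary without a cation. On control of C5 and C10 this is stronger than the chosen route.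
- Against: C4 emerges from A1 as a spiro carbon bearing two equivalent CH2O arms. They must later be told apart, one deoxygenated to C19 and one kept as C18, at the centre that defines the target. The dienophile of A1 is a β,β-disubstituted enal with a fully substituted terminus C10, so its reactivity is low. A1 also carries a silyl dienol ether that must be made late. After the cycloaddition, A2 still needs hydrogenation of C6=C7, oxidation and methylenation at C8, and a four-carbon extension at C11.
- Comparison: the chosen strategy fixes C4 directly with its final substituents and needs fewer redox corrections. It pays with a cationic ring B closure that is less secure than a cycloaddition.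

**Alternative 2:** Ring B is cut at C9–C10 and C7–C8, with C11 tied to the C18 oxygen. Forward, the butynoate ester A3 would be heated to give the bridged lactone A4.
- For: the tether relays the C4 configuration to C10 through a rigid transition state, and no cation is involved. On C10 it is stronger than the chosen closure. C18–O and C11 are in place from the start.
- Against: the diene terminus C10 of A3 is fully substituted and the dienophile is an internal alkynoate held in a seven-membered ester tether, so forcing temperatures are expected. A4 has two misplaced double bonds. C5=C6 must be reduced to give the trans H5. The tetrasubstituted C8=C9 bond must be moved to the exocyclic C8=C17 position with C9–H set, against the thermodynamic preference. C11 must be brought from the lactone level to CH2 and extended. The quaternary C4 of A3 must also be made in enantiopure form beforehand, which is the problem the chosen key step solves.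
- Comparison: the chosen strategy is shorter and leaves no alkene to relocate. It gives up the pericyclic control of C10.

**Alternative 3:** Ring A is annulated onto ring B, cutting C9–C11, C10–C1 and C4=C5. Forward, the cuprate derived from Grignard reagent A6 would add to C9 of the siloxy enone A5 anti to the C8 oxygen. The C10 enolate would add to the silyl vinyl ketone A7, and base-induced desilylation and aldol condensation would give the octalone A8.
- For: C9 and C10 are set by anti addition and anti alkylation of an enolate, which is well-precedented and free of cations. The side chain enters convergently. On C9 and C10 it is stronger than the chosen route.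
- Against: C4 and C5 remain open after A8. A reductive alkylation of the enone must bring in an oxygenated one-carbon electrophile on the α face, and the C3 ketone must then be deleted. The C8 oxygen of A8 needs deprotection, oxidation and methylenation. The ketal-masked C13 ketone leads to an E/Z mixture on olefination. Capture of a fully substituted C10 enolate next to a branched C9 is also slow.
- Comparison: the chosen strategy delivers C4 with both ligands final, leaves nothing at C3 to remove, and sets C13=C14 by carbometallation. The total step count is lower.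

Key step: step 4

Remarks and assumptions on the chemistry:
- Atom labels C1–C20 are those of the labdane skeleton of 26 and are used for all intermediates.
- Assumption: ligand L is the phosphoramidite from 2,2'-biphenol and bis[(R)-1-(naphthalen-2-yl)ethyl]amine, taken to deliver methyl to the face of 5 that gives (3R)-8. If the first run shows the opposite sense, the (S,S) ligand is used and nothing else changes.
- Assumption: methyl addition in step 5 is drawn as equatorial (C10 hydroxyl β). The C10 epimer would serve equally, because C10 becomes planar in step 10.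
- Compound 18 is a mixture of C9 epimers in equilibrium with its cyclic hemiketal. The C9 configuration drawn for 19 is the one expected from the chelated Z-enol and is erased in step 11.

## Route

Step 1
Reactants: 1 cyclohexane-1,3-dione
Product: 2 3-oxocyclohex-1-en-1-yl trifluoromethanesulfonate
Conditions: Tf2O, pyridine, CH2Cl2, −78 → 0 °C
Reagents that add atoms: trifluoromethanesulfonic anhydride, O=S(=O)(OS(=O)(=O)C(F)(F)F)C(F)(F)F
Why: O-Sulfonylation of the enol form of the 1,3-dione gives the vinylogous acyl triflate, a standard enol triflate formation.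

Step 2
Reactants: 2 3-oxocyclohex-1-en-1-yl trifluoromethanesulfonate; 3 (tributylstannyl)methanol
Product: 4 3-(hydroxymethyl)cyclohex-2-en-1-one
Conditions: Pd(PPh3)4 (5 mol %), LiCl, 1,4-dioxane, 90 °C
Reagents that add atoms: none
Why: Stille coupling: the electron-poor vinyl triflate adds oxidatively to zerovalent palladium, chloride exchange and transmetallation transfer the hydroxymethyl group from tin, and reductive elimination forms C4–C18. The free hydroxymethyl group is transferred because a lithiated silyloxymethyl reagent would rearrange by silyl migration from oxygen to carbon.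

Step 3
Reactants: 4 3-(hydroxymethyl)cyclohex-2-en-1-one
Product: 5 3-{[(triisopropylsilyl)oxy]methyl}cyclohex-2-en-1-one
Conditions: iPr3SiCl, imidazole, DMF, 23 °C
Reagents that add atoms: chlorotri(propan-2-yl)silane, CC(C)[Si](Cl)(C(C)C)C(C)C
Why: Silylation of the primary allylic alcohol. The bulky silyl ether should survive the organometallic, oxidative and Lewis-acidic steps and makes CH2O the larger substituent at C4.

Step 4
Reactants: 5 3-{[(triisopropylsilyl)oxy]methyl}cyclohex-2-en-1-one; 6 trimethylaluminium; 7 allyl iodide (3-iodoprop-1-ene)
Product: 10 (2S,3R)-3-methyl-2-(prop-2-en-1-yl)-3-{[(triisopropylsilyl)oxy]methyl}cyclohexan-1-one, via dimethylaluminium enolate 8 (not isolated), via lithium trimethylaluminate enolate 9 (not isolated)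
Conditions: Cu(O2CC4H3S) (copper thiophene-2-carboxylate, 5 mol %), phosphoramidite L (10 mol %), Et2O, −30 °C; then MeLi, THF, DMPU, −30 → 0 °C
Reagents that add atoms: none
Why: Transmetallation from 6 gives a methylcopper–phosphoramidite species (monovalent copper) that binds the enone, adds to C3 (labdane C4) and eliminates reductively, which creates the quaternary centre and the regiodefined aluminium enolate 8 between C1 and C2 (labdane C10 and C5). The closest known reaction type is the copper-catalysed enantioselective conjugate addition of trialkylaluminium reagents to 3-substituted cyclohexenones with alkylation of the resulting enolate. The step closes no ring; it forms C4–C19 and C5–C6 and two stereocentres. The C3 configuration is set by the chiral ligand on copper, and the ring makes the two β-substituents (ring CH2 and CH2OSi) unambiguous. Because 8 is too covalent to react with 7, MeLi converts it into the aluminate 9, which is allylated at carbon in THF/DMPU. The C2 configuration is substrate-controlled: 7 approaches C2 of the half-chair enolate axially, anti to the pseudoaxial C3 substituent, and the conformer with the bulky CH2OSi group pseudoaxial leaves only the methyl group gauche to the incoming electrophile, so allyl should end trans to CH2OSi. The step needs enantioface selectivity at C3 (ligand), C- over O-allylation (soft iodide) and trans selectivity at C2 (size difference between CH2OSi(iPr)3 and CH3). The C2 epimers are separable ketones, and the minor one can be re-equilibrated with base, although the thermodynamic bias is expected to be small.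

Step 5
Reactants: 10 (2S,3R)-3-methyl-2-(prop-2-en-1-yl)-3-{[(triisopropylsilyl)oxy]methyl}cyclohexan-1-one
Product: 11 (1R,2S,3R)-1,3-dimethyl-2-(prop-2-en-1-yl)-3-{[(triisopropylsilyl)oxy]methyl}cyclohexan-1-ol
Conditions: CeCl3, MeLi, THF, −78 °C
Reagents that add atoms: methyllithium, [Li]C
Why: 1,2-Addition of the weakly basic organocerium reagent to the hindered, enolisable ketone installs C20 without epimerising C2 (labdane C5). Attack should be equatorial because the axial C3 methyl group blocks the other face, but the carbinol configuration is irrelevant since C10 becomes planar in step 10.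

Step 6
Reactants: 11 (1R,2S,3R)-1,3-dimethyl-2-(prop-2-en-1-yl)-3-{[(triisopropylsilyl)oxy]methyl}cyclohexan-1-ol
Product: 12 (1R,2S,3R)-2-(3-hydroxypropyl)-1,3-dimethyl-3-{[(triisopropylsilyl)oxy]methyl}cyclohexan-1-ol
Conditions: 9-BBN, THF, 0 → 23 °C; then NaOH, H2O2, 0 °C
Reagents that add atoms: hydrogen peroxide, OO
Why: Anti-Markovnikov hydroboration–oxidation of the terminal alkene places oxygen on the terminal carbon (C8). The hindered tertiary alcohol and the silyl ether should be unaffected.

Step 7
Reactants: 12 (1R,2S,3R)-2-(3-hydroxypropyl)-1,3-dimethyl-3-{[(triisopropylsilyl)oxy]methyl}cyclohexan-1-ol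
Product: 13 (4aS,5R,8aR)-5,8a-dimethyl-5-{[(triisopropylsilyl)oxy]methyl}octahydro-2H-chromen-2-one
Conditions: TEMPO (cat.), PhI(OAc)2, CH2Cl2, 23 °C
Reagents that add atoms: none
Why: Oxidative lactonisation: the oxoammonium salt from TEMPO oxidises the primary alcohol to the C8 aldehyde, which closes onto the tertiary hydroxyl as a lactol and is oxidised once more; a tertiary alcohol cannot be oxidised. The lactone protects the C10 hydroxyl and raises C8 to the acid oxidation level.

Step 8
Reactants: 14 (5-chloropent-1-yn-1-yl)trimethylsilane
Product: 16 methyl 6-(trimethylsilyl)hex-5-ynoate, via Grignard reagent 15 (not isolated)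
Conditions: Mg, THF, reflux; then inverse addition to ClCO2Me (excess), THF, −78 → 0 °C
Reagents that add atoms: methyl chloroformate, COC(=O)Cl
Why: Grignard formation from the primary chloride and acylation with excess chloroformate by inverse addition should stop at the ester. The silyl group masks the alkyne C–H.

Step 9
Reactants: 13 (4aS,5R,8aR)-5,8a-dimethyl-5-{[(triisopropylsilyl)oxy]methyl}octahydro-2H-chromen-2-one; 16 methyl 6-(trimethylsilyl)hex-5-ynoate
Product: 18 methyl 5-[(1S,2R,6R)-2-hydroxy-2,6-dimethyl-6-{[(triisopropylsilyl)oxy]methyl}cyclohexyl]-3-oxo-2-[4-(trimethylsilyl)but-3-yn-1-yl]pentanoate, via lithium ester enolate 17 (not isolated)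
Conditions: LiN(iPr)2, THF, −78 °C; then 13, −78 → −20 °C; aq. NH4Cl
Reagents that add atoms: none
Why: Crossed Claisen acylation: enolate 17 attacks the lactone carbonyl C8, the ring opens to the tertiary alkoxide, and the β-keto ester is deprotonated by a second equivalent of enolate, which drives the reaction. Both C9 epimers and the hemiketal form converge in step 10.

Step 10
Reactants: 18 methyl 5-[(1S,2R,6R)-2-hydroxy-2,6-dimethyl-6-{[(triisopropylsilyl)oxy]methyl}cyclohexyl]-3-oxo-2-[4-(trimethylsilyl)but-3-yn-1-yl]pentanoate
Product: 19 methyl (1R,4aR,5R,8aS)-5,8a-dimethyl-2-oxo-5-{[(triisopropylsilyl)oxy]methyl}-1-[4-(trimethylsilyl)but-3-yn-1-yl]decahydronaphthalene-1-carboxylate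
Conditions: SnCl4, CH2Cl2, −78 → −20 °C
Reagents that add atoms: none
Why: SnCl4 ionises the tertiary C10–O bond and holds the β-keto ester as its chelated Z-enol, whose C9 attacks the C10 cation through a chair; this is the Lewis-acid cation–enol cyclisation used to terminate cation–olefin cyclisations with β-keto esters. C9 enters on the α lobe of C10 because the β face is shielded by the axial C19 methyl group, which should give the trans fusion with C20 β. The ester makes C9 the only enol carbon that can reach C10, and capture at the enol oxygen is reversible under these conditions.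

Step 11
Reactants: 19 methyl (1R,4aR,5R,8aS)-5,8a-dimethyl-2-oxo-5-{[(triisopropylsilyl)oxy]methyl}-1-[4-(trimethylsilyl)but-3-yn-1-yl]decahydronaphthalene-1-carboxylate
Product: 20 (1R,4aR,5R,8aS)-5,8a-dimethyl-5-{[(triisopropylsilyl)oxy]methyl}-1-[4-(trimethylsilyl)but-3-yn-1-yl]octahydronaphthalen-2(1H)-one
Conditions: LiCl, H2O, DMSO, 150 °C
Reagents that add atoms: none
Why: Krapcho dealkoxycarbonylation: chloride demethylates the ester, the β-keto carboxylate loses CO2, and the enol is protonated at C9. At this temperature C9 should equilibrate to the epimer with the chain equatorial (β), the configuration of the target.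

Step 12
Reactants: 20 (1R,4aR,5R,8aS)-5,8a-dimethyl-5-{[(triisopropylsilyl)oxy]methyl}-1-[4-(trimethylsilyl)but-3-yn-1-yl]octahydronaphthalen-2(1H)-one
Product: 21 trimethyl{4-[(1S,4aR,5R,8aR)-5,8a-dimethyl-2-methylidene-5-{[(triisopropylsilyl)oxy]methyl}decahydronaphthalen-1-yl]but-1-yn-1-yl}silane
Conditions: Ph3PCH3Br, NaN(SiMe3)2, THF, 0 → 65 °C
Reagents that add atoms: methyltriphenylphosphonium bromide, C[P+](c1ccccc1)(c1ccccc1)c1ccccc1.[Br-]
Why: Wittig methylenation of the C8 ketone. Any base-induced epimerisation at C9 returns the same equatorial epimer, and partial loss of the alkynyl silyl group would be harmless because step 13 removes it.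

Step 13
Reactants: 21 trimethyl{4-[(1S,4aR,5R,8aR)-5,8a-dimethyl-2-methylidene-5-{[(triisopropylsilyl)oxy]methyl}decahydronaphthalen-1-yl]but-1-yn-1-yl}silane
Product: 22 [(1R,4aR,5S,8aR)-5-(but-3-yn-1-yl)-1,4a-dimethyl-6-methylidenedecahydronaphthalen-1-yl]methanol
Conditions: Bu4NF, THF, 23 → 45 °C
Reagents that add atoms: none
Why: Fluoride cleaves the Si–O bond of the silyl ether and the Si–C(sp) bond of the alkynylsilane in one operation. No stereocentre is touched.

Step 14
Reactants: 22 [(1R,4aR,5S,8aR)-5-(but-3-yn-1-yl)-1,4a-dimethyl-6-methylidenedecahydronaphthalen-1-yl]methanol; 6 trimethylaluminium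
Product: 25 (2E)-5-[(1S,4aR,5R,8aR)-5-(hydroxymethyl)-5,8a-dimethyl-2-methylidenedecahydronaphthalen-1-yl]-3-methylpent-2-enoic acid, via alkenyldimethylalane 23 (not isolated), via lithium alkenylalanate 24 (not isolated)
Conditions: Cp2ZrCl2 (cat.), CH2Cl2, 0 → 23 °C; volatiles removed; THF, n-BuLi, −78 °C; CO2, −78 → 0 °C; aq. HCl
Reagents that add atoms: carbon dioxide, O=C=O
Why: Zirconium-catalysed carboalumination (Negishi) adds CH3 and Al syn across the terminal alkyne with CH3 on the internal carbon C13, so C13=C14 is E. The alkenyl group of alanate 24 is then carboxylated with retention. The first equivalent of 6 is consumed by the hydroxyl group, and the 1,1-disubstituted C8=C17 alkene should not react.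

Step 15
Reactants: 25 (2E)-5-[(1S,4aR,5R,8aR)-5-(hydroxymethyl)-5,8a-dimethyl-2-methylidenedecahydronaphthalen-1-yl]-3-methylpent-2-enoic acid
Product: 26 (2E)-5-[(1S,4aR,5R,8aR)-5-[(acetyloxy)methyl]-5,8a-dimethyl-2-methylidenedecahydronaphthalen-1-yl]-3-methylpent-2-enoic acid
Conditions: Ac2O, pyridine, DMAP (cat.), CH2Cl2, 23 °C; then aq. NaHCO3, THF; acidify to pH 3
Reagents that add atoms: acetic anhydride, CC(=O)OC(C)=O
Why: Acetylation of the primary neopentyl alcohol. The carboxylic acid forms a mixed anhydride that the bicarbonate work-up hydrolyses, so no ester has to be cleaved beside the acetate.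

## Compound list

1 | cyclohexane-1,3-dione | O=C1CCCC(=O)C1 | starting material
2 | 3-oxocyclohex-1-en-1-yl trifluoromethanesulfonate | O=C1C=C(OS(=O)(=O)C(F)(F)F)CCC1 | intermediate
3 | (tributylstannyl)methanol | OC[Sn](CCCC)(CCCC)CCCC | starting material
4 | 3-(hydroxymethyl)cyclohex-2-en-1-one | O=C1C=C(CO)CCC1 | intermediate
5 | 3-{[(triisopropylsilyl)oxy]methyl}cyclohex-2-en-1-one | O=C1C=C(CO[Si](C(C)C)(C(C)C)C(C)C)CCC1 | intermediate
6 | trimethylaluminium | C[Al](C)C | starting material
7 | allyl iodide (3-iodoprop-1-ene) | C=CCI | starting material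
8 | dimethyl{[(3R)-3-methyl-3-{[(triisopropylsilyl)oxy]methyl}cyclohex-1-en-1-yl]oxy}alumane (not isolated) | C[Al](C)OC1=C[C@](C)(CO[Si](C(C)C)(C(C)C)C(C)C)CCC1 | intermediate
9 | lithium trimethyl{[(3R)-3-methyl-3-{[(triisopropylsilyl)oxy]methyl}cyclohex-1-en-1-yl]oxy}aluminate (not isolated) | [Li+].C[Al-](C)(C)OC1=C[C@](C)(CO[Si](C(C)C)(C(C)C)C(C)C)CCC1 | intermediate
10 | (2S,3R)-3-methyl-2-(prop-2-en-1-yl)-3-{[(triisopropylsilyl)oxy]methyl}cyclohexan-1-one | C=CC[C@H]1[C@](C)(CO[Si](C(C)C)(C(C)C)C(C)C)CCCC1=O | intermediate
11 | (1R,2S,3R)-1,3-dimethyl-2-(prop-2-en-1-yl)-3-{[(triisopropylsilyl)oxy]methyl}cyclohexan-1-ol | C=CC[C@H]1[C@](C)(CO[Si](C(C)C)(C(C)C)C(C)C)CCC[C@@]1(C)O | intermediate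
12 | (1R,2S,3R)-2-(3-hydroxypropyl)-1,3-dimethyl-3-{[(triisopropylsilyl)oxy]methyl}cyclohexan-1-ol | OCCC[C@H]1[C@](C)(CO[Si](C(C)C)(C(C)C)C(C)C)CCC[C@@]1(C)O | intermediate
13 | (4aS,5R,8aR)-5,8a-dimethyl-5-{[(triisopropylsilyl)oxy]methyl}octahydro-2H-chromen-2-one | O=C1CC[C@H]2[C@](C)(CO[Si](C(C)C)(C(C)C)C(C)C)CCC[C@@]2(C)O1 | intermediate
14 | (5-chloropent-1-yn-1-yl)trimethylsilane | ClCCCC#C[Si](C)(C)C | starting material
15 | chloro[5-(trimethylsilyl)pent-4-yn-1-yl]magnesium (not isolated) | Cl[Mg]CCCC#C[Si](C)(C)C | intermediate
16 | methyl 6-(trimethylsilyl)hex-5-ynoate | COC(=O)CCCC#C[Si](C)(C)C | intermediate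
17 | lithium 1-methoxy-6-(trimethylsilyl)hex-1-en-5-yn-1-olate (not isolated) | COC(O[Li])=CCCC#C[Si](C)(C)C | intermediate
18 | methyl 5-[(1S,2R,6R)-2-hydroxy-2,6-dimethyl-6-{[(triisopropylsilyl)oxy]methyl}cyclohexyl]-3-oxo-2-[4-(trimethylsilyl)but-3-yn-1-yl]pentanoate (C2 epimers) | COC(=O)C(CCC#C[Si](C)(C)C)C(=O)CC[C@H]1[C@](C)(CO[Si](C(C)C)(C(C)C)C(C)C)CCC[C@@]1(C)O | intermediate
19 | methyl (1R,4aR,5R,8aS)-5,8a-dimethyl-2-oxo-5-{[(triisopropylsilyl)oxy]methyl}-1-[4-(trimethylsilyl)but-3-yn-1-yl]decahydronaphthalene-1-carboxylate | COC(=O)[C@@]1(CCC#C[Si](C)(C)C)C(=O)CC[C@H]2[C@](C)(CO[Si](C(C)C)(C(C)C)C(C)C)CCC[C@]12C | intermediate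
20 | (1R,4aR,5R,8aS)-5,8a-dimethyl-5-{[(triisopropylsilyl)oxy]methyl}-1-[4-(trimethylsilyl)but-3-yn-1-yl]octahydronaphthalen-2(1H)-one | O=C1CC[C@H]2[C@](C)(CO[Si](C(C)C)(C(C)C)C(C)C)CCC[C@]2(C)[C@H]1CCC#C[Si](C)(C)C | intermediate
21 | trimethyl{4-[(1S,4aR,5R,8aR)-5,8a-dimethyl-2-methylidene-5-{[(triisopropylsilyl)oxy]methyl}decahydronaphthalen-1-yl]but-1-yn-1-yl}silane | C=C1CC[C@H]2[C@](C)(CO[Si](C(C)C)(C(C)C)C(C)C)CCC[C@]2(C)[C@H]1CCC#C[Si](C)(C)C | intermediate
22 | [(1R,4aR,5S,8aR)-5-(but-3-yn-1-yl)-1,4a-dimethyl-6-methylidenedecahydronaphthalen-1-yl]methanol | C=C1CC[C@H]2[C@](C)(CO)CCC[C@]2(C)[C@H]1CCC#C | intermediate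
23 | (E)-alkenyldimethylalane from 22: Al on C14, CH3 on C13, C18–O–AlMe2 (not isolated) | C=C1CC[C@H]2[C@](C)(CO[Al](C)C)CCC[C@]2(C)[C@H]1CC/C(C)=C/[Al](C)C | intermediate
24 | lithium butyl(dimethyl)alkenylalanate from 23 (not isolated) | [Li+].C=C1CC[C@H]2[C@](C)(CO[Al](C)C)CCC[C@]2(C)[C@H]1CC/C(C)=C/[Al-](C)(C)CCCC | intermediate
25 | (2E)-5-[(1S,4aR,5R,8aR)-5-(hydroxymethyl)-5,8a-dimethyl-2-methylidenedecahydronaphthalen-1-yl]-3-methylpent-2-enoic acid | C=C1CC[C@H]2[C@](C)(CO)CCC[C@]2(C)[C@H]1CC/C(C)=C/C(=O)O | intermediate
26 | (2E)-5-[(1S,4aR,5R,8aR)-5-[(acetyloxy)methyl]-5,8a-dimethyl-2-methylidenedecahydronaphthalen-1-yl]-3-methylpent-2-enoic acid | C=C1CC[C@H]2[C@](C)(COC(C)=O)CCC[C@]2(C)[C@H]1CC/C(C)=C/C(=O)O | target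

## Step count and least certain steps

Total step count: 15. Longest linear sequence: 14 steps (steps 1–7 and 9–15); step 8 is the side branch.

**Step 4 (key step).** The most likely failure is insufficient facial discrimination in the allylation of C5. The two C4 substituents differ mainly at a distance from the ring, and the two C5 epimers are close in energy, so base equilibration cannot be relied on to correct a poor ratio. Coordination of aluminium to the silyl ether oxygen could also lower the enantioselectivity at C4. Proton exchange between product and enolate could lead to double allylation.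

The fallback keeps the conjugate addition and replaces the enolate alkylation by a catalyst-controlled allylation. It sets out from 5. The enolate, activated with MeLi as in step 4, is O-acylated with allyl chloroformate to give prop-2-en-1-yl (3R)-3-methyl-3-{[(triisopropylsilyl)oxy]methyl}cyclohex-1-en-1-yl carbonate F1. After isolation, F1 undergoes decarboxylative allylation (Tsuji type) with Pd2(dba)3 (zerovalent palladium; dba = dibenzylideneacetone) and the enantiomer of tert-butyl-PHOX that reinforces the substrate bias, in THF at 23 °C. The route is rejoined at 10.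

**Step 10.** Three processes threaten the closure:
- Loss of the C5 configuration: the C10 cation can lose the C5 proton to give the tetrasubstituted C5=C10 alkene, and re-protonation would scramble C5 relative to C4.
- Slow C–C bond formation: two adjacent fully substituted carbons (C9, C10) are joined, which lengthens the life of the cation.
- Diversion: the silyl ether oxygen or an exocyclic C10=C20 alkene attacking the activated C8 carbonyl could take material away.

The fallback changes the order of bond formation so that the closure makes only one quaternary centre. It sets out from 13. Acylation of the lithium enolate of methyl acetate by 13 gives methyl 5-[(1S,2R,6R)-2-hydroxy-2,6-dimethyl-6-{[(triisopropylsilyl)oxy]methyl}cyclohexyl]-3-oxopentanoate F2. F2 is closed with SnCl4 as in step 10 to methyl (1R,4aR,5R,8aS)-5,8a-dimethyl-2-oxo-5-{[(triisopropylsilyl)oxy]methyl}decahydronaphthalene-1-carboxylate F3, the best-precedented form of this cyclisation. The side chain is then attached by C-alkylation of F3 at C9 with (4-iodobut-1-yn-1-yl)trimethylsilane F4 (Cs2CO3, DMF), which returns the route to 19.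

**Step 9.** The lactone carbonyl is flanked by a tertiary alkoxy group, and its C7 protons can be removed by the ester enolate. Proton transfer in place of acylation would return starting materials.

The fallback replaces the acylation by an aldol addition followed by oxidation. It sets out from 13. Reduction with iBu2AlH at −78 °C gives (4aS,5R,8aR)-5,8a-dimethyl-5-{[(triisopropylsilyl)oxy]methyl}octahydro-2H-chromen-2-ol F5. The open hydroxy aldehyde form of F5 adds excess enolate 17 to give methyl 3-hydroxy-5-[(1S,2R,6R)-2-hydroxy-2,6-dimethyl-6-{[(triisopropylsilyl)oxy]methyl}cyclohexyl]-2-[4-(trimethylsilyl)but-3-yn-1-yl]pentanoate F6. Oxidation of the secondary alcohol of F6 with Dess–Martin periodinane rejoins the route at 18.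

**Step 14.** The alanate may be protonated or may transfer an alkyl group instead of the alkenyl group during carboxylation. The aluminium alkoxide at C18 may also slow the carboalumination.

The fallback introduces C15 by palladium catalysis instead. It sets out from 22. Carboalumination as in step 14 followed by iodinolysis gives [(1R,4aR,5S,8aR)-5-[(3E)-4-iodo-3-methylbut-3-en-1-yl]-1,4a-dimethyl-6-methylidenedecahydronaphthalen-1-yl]methanol F7. Hydroxycarbonylation of F7 (Pd(OAc)2, PPh3, CO, K2CO3, DMF/H2O) rejoins the route at 25.

**Step 12.** The C8 ketone lies next to the branched C9 and a quaternary C10. The ylide may act as a base, so enolisation could compete with addition and conversion could stall.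

The fallback is a two-stage Peterson olefination. It sets out from 20. Addition of Me3SiCH2Li in the presence of CeCl3 gives (1R,4aR,5R,8aS)-5,8a-dimethyl-5-{[(triisopropylsilyl)oxy]methyl}-1-[4-(trimethylsilyl)but-3-yn-1-yl]-2-[(trimethylsilyl)methyl]decahydronaphthalen-2-ol F8 (either C2 epimer). Elimination of F8 with KH in THF rejoins the route at 21.

## Further compounds

F1 | step 4 | prop-2-en-1-yl (3R)-3-methyl-3-{[(triisopropylsilyl)oxy]methyl}cyclohex-1-en-1-yl carbonate | C=CCOC(=O)OC1=C[C@](C)(CO[Si](C(C)C)(C(C)C)C(C)C)CCC1
F2 | step 10 | methyl 5-[(1S,2R,6R)-2-hydroxy-2,6-dimethyl-6-{[(triisopropylsilyl)oxy]methyl}cyclohexyl]-3-oxopentanoate | COC(=O)CC(=O)CC[C@H]1[C@](C)(CO[Si](C(C)C)(C(C)C)C(C)C)CCC[C@@]1(C)O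
F3 | step 10 | methyl (1R,4aR,5R,8aS)-5,8a-dimethyl-2-oxo-5-{[(triisopropylsilyl)oxy]methyl}decahydronaphthalene-1-carboxylate | COC(=O)[C@H]1C(=O)CC[C@H]2[C@](C)(CO[Si](C(C)C)(C(C)C)C(C)C)CCC[C@]12C
F4 | step 10 | (4-iodobut-1-yn-1-yl)trimethylsilane | C[Si](C)(C)C#CCCI
F5 | step 9 | (4aS,5R,8aR)-5,8a-dimethyl-5-{[(triisopropylsilyl)oxy]methyl}octahydro-2H-chromen-2-ol (anomers) | OC1CC[C@H]2[C@](C)(CO[Si](C(C)C)(C(C)C)C(C)C)CCC[C@@]2(C)O1
F6 | step 9 | methyl 3-hydroxy-5-[(1S,2R,6R)-2-hydroxy-2,6-dimethyl-6-{[(triisopropylsilyl)oxy]methyl}cyclohexyl]-2-[4-(trimethylsilyl)but-3-yn-1-yl]pentanoate (diastereomers at C2 and C3) | COC(=O)C(CCC#C[Si](C)(C)C)C(O)CC[C@H]1[C@](C)(CO[Si](C(C)C)(C(C)C)C(C)C)CCC[C@@]1(C)O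
F7 | step 14 | [(1R,4aR,5S,8aR)-5-[(3E)-4-iodo-3-methylbut-3-en-1-yl]-1,4a-dimethyl-6-methylidenedecahydronaphthalen-1-yl]methanol | C=C1CC[C@H]2[C@](C)(CO)CCC[C@]2(C)[C@H]1CC/C(C)=C/I
F8 | step 12 | (1R,4aR,5R,8aS)-5,8a-dimethyl-5-{[(triisopropylsilyl)oxy]methyl}-1-[4-(trimethylsilyl)but-3-yn-1-yl]-2-[(trimethylsilyl)methyl]decahydronaphthalen-2-ol (either C2 epimer) | C[Si](C)(C)CC1(O)CC[C@H]2[C@](C)(CO[Si](C(C)C)(C(C)C)C(C)C)CCC[C@]2(C)[C@H]1CCC#C[Si](C)(C)C
A1 | alternative 1 | (2E)-6-{5-[(1E,3E)-4-(tert-butyldimethylsilyloxy)buta-1,3-dien-1-yl]-2,2-dimethyl-1,3-dioxan-5-yl}-3-methylhex-2-enal | O=C/C=C(\C)CCCC1(/C=C/C=C/O[Si](C)(C)C(C)(C)C)COC(C)(C)OC1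
A2 | alternative 1 | trans-fused Diels–Alder adduct: octalin with C6=C7, 8β-(tert-butyldimethylsilyloxy), 9β-formyl, 10β-methyl and a spiro 2,2-dimethyl-1,3-dioxane at C4 (labdane numbering) | [C@H]1(O[Si](C)(C)C(C)(C)C)C=C[C@H]2C3(COC(C)(C)OC3)CCC[C@]2(C)[C@H]1C=O
A3 | alternative 2 | [(1R)-2-ethenyl-1,3-dimethylcyclohex-2-en-1-yl]methyl but-2-ynoate | CC#CC(=O)OC[C@]1(C)CCCC(C)=C1C=C
A4 | alternative 2 | bridged lactone of the hexalin with C5=C6 and C8=C9, 10β-methyl, C11 carbonyl esterified by the C18 oxygen (labdane numbering) | CC1=C2C(=O)OC[C@]3(C)CCC[C@@]2(C)C3=CC1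
A5 | alternative 3 | (4R)-4-(tert-butyldimethylsilyloxy)-2-methylcyclohex-2-en-1-one | CC1=C[C@H](O[Si](C)(C)C(C)(C)C)CCC1=O
A6 | alternative 3 | bromo[2-(2-methyl-1,3-dioxolan-2-yl)ethyl]magnesium | Br[Mg]CCC1(C)OCCO1
A7 | alternative 3 | 2-(trimethylsilyl)pent-1-en-3-one | CCC(=O)C(=C)[Si](C)(C)C
A8 | alternative 3 | 8α-(tert-butyldimethylsilyloxy)-4,10-dimethyl-9β-[2-(2-methyl-1,3-dioxolan-2-yl)ethyl]octal-4-en-3-one (labdane numbering) | [C@@H]1(O[Si](C)(C)C(C)(C)C)CCC2=C(C)C(=O)CC[C@]2(C)[C@H]1CCC1(C)OCCO1
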